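(Readings and results were computed on assumed constants; the scatter is artificial.)

The earliest reading of any run comes at 2.00 min, much later than the 1.2 s asked about, so flat readings must speak for a start that none of them shows.

in all of them: substrate 0.43 M; capture agent 0.129 M
- south-east: first nucleophile 0.21 M; second nucleophile 0.215 M; run made earlier
- east: first nucleophile 0.86 M; second nucleophile 0.215 M; run made earlier
- north-east: first nucleophile 0.43 M; second nucleophile 0.11 M; run made earlier
- flask: first nucleophile 0.430 M; second nucleophile 0.215 M; time 20 min

| run | time / min | other capture product / % | target / % | substrate / % |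
|---|---|---|---|---|
| south-east | 5.00 | 42.9 | 26.3 | 0.2 |
| south-east | 10.0 | 43.8 | 25.9 | 0 |
| south-east | 15.0 | 43.4 | 25.8 | 0 |
| south-east | 20.0 | 42.9 | 25.5 | 0 |
| south-east | 25.0 | 43.8 | 24.9 | 0.1 |
| east | 2.00 | 25.7 | 52.1 | 0 |
| east | 6.00 | 26.5 | 52.0 | 0.8 |
| east | 12.0 | 25.9 | 52.0 | 0 |
| east | 15.0 | 25.4 | 53.0 | 0.1 |
| east | 25.0 | 25.3 | 53.1 | 0 |
| north-east | 5.00 | 22.2 | 47.4 | 0.4 |
| north-east | 10.0 | 20.4 | 47.5 | 0 |
| north-east | 15.0 | 20.2 | 47.0 | 0 |
| north-east | 20.0 | 21.6 | 46.8 | 0.7 |
| north-east | 25.0 | 20.9 | 47.6 | 0.8 |

(each reading ± 0.5 percentage points)

- a reading or a percentage of target counts all its forms, free or not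

- ratio of other capture product to target at 1.2 s
- ratio of other capture product to target at 40 s
- ratio of other capture product to target at 20 min

At the start of the flask, the ratio of other capture product to target is a ratio of two capture rates: the selectivity factor times second nucleophile over first nucleophile. I reckon that factor two ways from the mean readings.

The first way is depletion: the logarithm of second nucleophile left over that of first nucleophile left, with target as the measure of first nucleophile consumed.

| run | other capture product | target | factor by depletion |
|---|---|---|---|
| south-east | 43.4% | 25.7% | 2.71 |
| east | 25.8% | 52.4% | 2.38 |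
| north-east | 21.1% | 47.3% | 2.71 |

These should be one number, but they are not. Also, 21.8% to 31.6% of the substrate is unseen, and any of it that passed through first nucleophile inflates this factor.

The second way asks less of target. Substrate not in other capture product, divided by the logarithmic fall of second nucleophile, is a straight line in mean first nucleophile, with slope one over the factor; a first-order side path sits in the intercept. Target enters just through that mean. South-east and east give 1.85 for the selectivity factor, the reactivity of second nucleophile over first per unit concentration; east and north-east give 1.73.

I trust the second way, so my start ratio for the flask, which I give for 1.2 s, is 0.927. For the end, the geometric mean of the south-east and east ratios gives 0.912. The earliest reading comes later than 40 s, so I can only expect a value near both there.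

The forecast says 1.28, 0.98 and 0.93, and reckons that “the second nucleophile is about 2.6 times more reactive per unit concentration”. We part at the start and nearly agree at the end.

    open intermediate → solvolysis product (k = 0.438 /s)
    substrate → open intermediate (k = 0.0703 /s)
    first nucleophile + open intermediate → target (k = 5.04 /M/s)
    target ⇌ isomer of the product (K = 0.283, k = 0.0109 /s)
    open intermediate + capture agent → trapped intermediate (k = 0.112 /M/s)
    second nucleophile + open intermediate → other capture product (k = 9.12 /M/s)
    crystals ⇌ target, rate k7*(cs7 - [target]) while solid is left; crystals form when [target] > cs7 (solubility = 0.200 M, k = 2.94 /s)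

The flask gives 0.898 at 1.2 s, 0.863 at 40 s and 0.918 at 20 min, with 11.0% of the substrate as isomer of the product beside 38.9% as target. Its leftovers, 29% of second nucleophile and 50% of first, give a factor of 1.81 by depletion. The neighbour flask with 0.73 M of substrate has the same nucleophile charges, so the reckoning keeps its start ratio at 0.927, and it shows 0.890. Its leftovers, 3.7% of second nucleophile and 16% of first, give 1.80. Its ratio at 20 min is 0.682.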